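**Plan**
- Retrosynthesis: the cyclohexene ring is cut at C15–Q6 (ring expansion), at C12–Q5 and C13–Q6 (formal [2+2]) and at C13–CH3. The decalin is cut at C4–C5 and C9–C10 (polyene cyclisation) and at C11–C12 (enolate alkylation).
- Enabling feature: Q6 of the cyclohexene ring (Q5, C12, C13, C14, C15, Q6) is α to the Q1 ketone, and C13=C14 is the enol position of a C13 ketone. A 1-silyloxy-1-vinylcyclobutane (Q5–C12–C13–Q6) fused to the enedione is therefore a β-silyloxy ketone that can open by retro-aldol and reclose at the vinyl terminus C15.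
- Forward order: rings A/B by epoxypolyene radical cyclisation, then the C9 side chain to a 2-silyloxydiene. The chromone is built and its aryl ring oxidised to the methoxyquinone. The two halves are joined as the cyclobutane, which is expanded to the cyclohexene. The silyloxy helper is then exchanged for CH3 and the protecting groups are removed.
- Stereochemistry: Sharpless epoxidation sets C3, which relays C4, C5, C9 and C10 and is then deleted. C7 comes from ketone reduction. Q5 and C12 come from the chiral titanium Lewis acid (face) and the (Z)-enol ether (relative). Q6 comes from the tether in the ring expansion.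

Key step: step 18

Remark: terpenoid carbons carry labdane numbers (C1–C20). The six carbons of the quinone-derived ring are Q1 (C=O next to the methoxy carbon), Q2 (C–OMe), Q3 (=CH), Q4 (C=O), Q5 (quaternary, bears the chromone) and Q6 (ring-fusion CH).
Remark: the TADDOLate antipode that selects the required quinone face is assigned by a test reaction; both antipodes of the ligand are equally available.

**Step 1**
Reactants: 1 (2E,6E)-farnesyl bromide; 2 methyl acetate
Product: 3 methyl (4E,8E)-5,9,13-trimethyltetradeca-4,8,12-trienoate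
Conditions: LiN(iPr)2, THF, −78 °C; then 1, DMPU, −78 → 0 °C
Reagents that add atoms: none
Why: SN2 alkylation of the lithium ester enolate by the primary allylic bromide should add the two carbons that become C12 and C13 without touching the E,E-alkenes.

**Step 2**
Reactants: 3 methyl (4E,8E)-5,9,13-trimethyltetradeca-4,8,12-trienoate
Product: 4 methyl (4E,8E,12E)-14-hydroxy-5,9,13-trimethyltetradeca-4,8,12-trienoate
Conditions: SeO2 (0.1 equiv), t-BuOOH, salicylic acid (cat.), CH2Cl2, 0 °C → rt
Reagents that add atoms: selenium dioxide (oxygen carrier), O=[Se]=O; tert-butyl hydroperoxide (terminal oxidant), CC(C)(C)OO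
Why: Catalytic SeO2 allylic oxidation (ene reaction, then [2,3]-sigmatropic shift) is known to take the (E)-methyl of the terminal isopropylidene unit of polyprenyl chains, the carbon that becomes the equatorial C18.

**Step 3**
Reactants: 4 methyl (4E,8E,12E)-14-hydroxy-5,9,13-trimethyltetradeca-4,8,12-trienoate
Product: 5 methyl (4E,8E)-11-[(2S,3S)-3-(hydroxymethyl)-3-methyloxiran-2-yl]-5,9-dimethylundeca-4,8-dienoate
Conditions: Ti(OiPr)4 (0.1 equiv), L-(+)-diethyl tartrate (0.12 equiv), t-BuOOH, 4 Å molecular sieves, CH2Cl2, −20 °C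
Reagents that add atoms: tert-butyl hydroperoxide, CC(C)(C)OO
Why: Sharpless asymmetric epoxidation of the (E)-2-methyl allylic alcohol with the L-(+)-tartrate should give the (2S,3S)-epoxide, so that the future C3 is S and can relay all ring A/B stereocentres.

**Step 4**
Reactants: 5 methyl (4E,8E)-11-[(2S,3S)-3-(hydroxymethyl)-3-methyloxiran-2-yl]-5,9-dimethylundeca-4,8-dienoate
Product: 6 methyl (4E,8E)-11-[(2S,3S)-3-(tert-butyldimethylsilyloxymethyl)-3-methyloxiran-2-yl]-5,9-dimethylundeca-4,8-dienoate
Conditions: TBSCl, imidazole, DMF, 0 °C → rt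
Reagents that add atoms: tert-butyldimethylsilyl chloride, CC(C)(C)[Si](C)(C)Cl
Why: Silylation of the primary alcohol prevents deoxygenation of the epoxy alcohol in the radical step and makes the future C18 substituent the larger group at C4.

**Step 5**
Reactants: 6 methyl (4E,8E)-11-[(2S,3S)-3-(tert-butyldimethylsilyloxymethyl)-3-methyloxiran-2-yl]-5,9-dimethylundeca-4,8-dienoate
Product: 7 methyl 18-(tert-butyldimethylsilyloxy)-3β-hydroxy-14,15,16-trinorlabd-8(17)-en-13-oate (4α-CH2OTBS, 4β-CH3, 5α-H, 9α-H, 10β-CH3)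
Conditions: Cp2TiCl2 (2.5 equiv), Mn dust, THF, rt (gives Cp2TiCl, trivalent titanium); slow addition of 6; then 1 M HCl, 0 °C
Reagents that add atoms: none
Why: Cp2TiCl should open the epoxide homolytically to the tertiary C4 radical, which undergoes the known epoxypolyene radical bicyclisation (two 6-endo closures through a chair–chair array with C3–O–Ti and the larger CH2OTBS group equatorial, giving the trans-decalin) and ends by titanium trapping and β-hydride elimination to the 8(17)-exocyclic alkene.

**Step 6**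
Reactants: 7 methyl 18-(tert-butyldimethylsilyloxy)-3β-hydroxy-14,15,16-trinorlabd-8(17)-en-13-oate
Product: 8 methyl 18-(tert-butyldimethylsilyloxy)-3β-(phenoxythiocarbonyloxy)-14,15,16-trinorlabd-8(17)-en-13-oate
Conditions: PhOC(S)Cl, pyridine, DMAP (cat.), CH2Cl2, rt
Reagents that add atoms: O-phenyl chlorothionoformate, S=C(Cl)Oc1ccccc1
Why: Acylation of the hindered secondary alcohol gives the thionocarbonate needed for radical deoxygenation.

**Step 7**
Reactants: 8 methyl 18-(tert-butyldimethylsilyloxy)-3β-(phenoxythiocarbonyloxy)-14,15,16-trinorlabd-8(17)-en-13-oate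
Product: 9 methyl 18-(tert-butyldimethylsilyloxy)-14,15,16-trinorlabd-8(17)-en-13-oate
Conditions: Bu3SnH, AIBN (cat.), toluene, 90 °C
Reagents that add atoms: none
Why: Barton–McCombie deoxygenation should remove the C3 oxygen that served only as the stereochemical relay; the secondary C3 radical is remote from the exocyclic alkene.

**Step 8**
Reactants: 9 methyl 18-(tert-butyldimethylsilyloxy)-14,15,16-trinorlabd-8(17)-en-13-oate
Product: 10 methyl 18-(tert-butyldimethylsilyloxy)-7α-hydroxy-14,15,16-trinorlabd-8(17)-en-13-oate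
Conditions: SeO2 (0.5 equiv), t-BuOOH, CH2Cl2, rt
Reagents that add atoms: selenium dioxide (oxygen carrier), O=[Se]=O; tert-butyl hydroperoxide (terminal oxidant), CC(C)(C)OO
Why: SeO2 allylic hydroxylation of the 1,1-disubstituted alkene should take the allylic CH2 (C7) in preference to the methine C9 and return the double bond to the 8(17) position; the axial 7α-alcohol expected here is corrected in steps 9 and 10.

**Step 9**
Reactants: 10 methyl 18-(tert-butyldimethylsilyloxy)-7α-hydroxy-14,15,16-trinorlabd-8(17)-en-13-oate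
Product: 11 methyl 18-(tert-butyldimethylsilyloxy)-7-oxo-14,15,16-trinorlabd-8(17)-en-13-oate
Conditions: Dess–Martin periodinane, NaHCO3, CH2Cl2, 0 °C
Reagents that add atoms: none
Why: Buffered Dess–Martin oxidation should give the exocyclic enone without moving the alkene into conjugation at C8–C9.

**Step 10**
Reactants: 11 methyl 18-(tert-butyldimethylsilyloxy)-7-oxo-14,15,16-trinorlabd-8(17)-en-13-oate
Product: 12 methyl 18-(tert-butyldimethylsilyloxy)-7β-hydroxy-14,15,16-trinorlabd-8(17)-en-13-oate
Conditions: NaBH4, CeCl3·7H2O, MeOH, −78 °C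
Reagents that add atoms: none
Why: Luche 1,2-reduction with axial hydride delivery from the α-face should give the equatorial 7β-alcohol.

**Step 11**
Reactants: 12 methyl 18-(tert-butyldimethylsilyloxy)-7β-hydroxy-14,15,16-trinorlabd-8(17)-en-13-oate
Product: 13 methyl 7β,18-bis(tert-butyldimethylsilyloxy)-14,15,16-trinorlabd-8(17)-en-13-oate
Conditions: TBSOTf, 2,6-lutidine, CH2Cl2, −78 → 0 °C
Reagents that add atoms: tert-butyldimethylsilyl trifluoromethanesulfonate, CC(C)(C)[Si](C)(C)OS(=O)(=O)C(F)(F)F
Why: Silylation of the allylic secondary alcohol protects it through the organometallic and Lewis-acid steps.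

**Step 12**
Reactants: 13 methyl 7β,18-bis(tert-butyldimethylsilyloxy)-14,15,16-trinorlabd-8(17)-en-13-oate
Product: 15 7β,18-bis(tert-butyldimethylsilyloxy)-16-norlabda-8(17),14-dien-13-one, via Weinreb amide 14 (not isolated)
Conditions: MeNHOMe·HCl, iPrMgCl, THF, −20 °C; then CH2=CHMgBr, −20 → 0 °C; inverse quench into cold 1 M HCl
Reagents that add atoms: vinylmagnesium bromide, C=C[Mg]Br
Why: Weinreb ketone synthesis in one flask should stop at the vinyl ketone because the chelated tetrahedral intermediate survives until the acidic quench, which also keeps the freed amine from adding to the enone.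

**Step 13**
Reactants: 15 7β,18-bis(tert-butyldimethylsilyloxy)-16-norlabda-8(17),14-dien-13-one
Product: 16 (12Z)-7β,13,18-tris(tert-butyldimethylsilyloxy)-16-norlabda-8(17),12,14-triene
Conditions: TBSOTf, Et3N, CH2Cl2, −78 → 0 °C
Reagents that add atoms: tert-butyldimethylsilyl trifluoromethanesulfonate, CC(C)(C)[Si](C)(C)OS(=O)(=O)C(F)(F)F
Why: Soft enolisation of the vinyl ketone toward its only α-CH2 (C12) should give the (Z)-2-silyloxydiene, which makes C12 nucleophilic and puts the temporary oxygen donor on C13.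

**Step 14**
Reactants: 17 2,4,6-trihydroxyacetophenone; 18 2,4,5-trimethoxybenzoyl chloride
Product: 20 5,7-dihydroxy-2-(2,4,5-trimethoxyphenyl)-4H-chromen-4-one, via diketone 19 (not isolated)
Conditions: LiN(SiMe3)2 (5 equiv), THF, −78 °C → rt; then AcOH, H2SO4 (cat.), 95 °C
Reagents that add atoms: none
Why: C-acylation of the polylithiated acetophenone (Baker–Venkataraman-type 1,3-diketone synthesis) followed by acid cyclodehydration is the standard one-flask route to 5,7-dihydroxyflavones.

**Step 15**
Reactants: 20 5,7-dihydroxy-2-(2,4,5-trimethoxyphenyl)-4H-chromen-4-one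
Product: 21 5,7-diacetoxy-2-(2,4,5-trimethoxyphenyl)-4H-chromen-4-one
Conditions: Ac2O, pyridine, DMAP (cat.), rt
Reagents that add atoms: acetic anhydride, CC(=O)OC(C)=O
Why: Acetylation caps both phenols as non-chelating, oxidation-resistant esters, so that the later titanium Lewis acid binds only the Q1 carbonyl/Q2 methoxy pair.

**Step 16**
Reactants: 21 5,7-diacetoxy-2-(2,4,5-trimethoxyphenyl)-4H-chromen-4-one
Product: 22 2-(5,7-diacetoxy-4-oxo-4H-chromen-2-yl)-5-methoxy-1,4-benzoquinone
Conditions: (NH4)2Ce(NO3)6 (2.5 equiv), MeCN/H2O 4:1, 0 °C, 15 min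
Reagents that add atoms: water, O
Why: Oxidative demethylation of the para-related 2′- and 5′-methoxy groups of the 1,2,4-trimethoxyarene by ceric ammonium nitrate should give the 2-methoxy-1,4-benzoquinone and leave the 4′-methoxy group as Q2–OMe.

**Step 17**
Reactants: 22 2-(5,7-diacetoxy-4-oxo-4H-chromen-2-yl)-5-methoxy-1,4-benzoquinone; 16 (12Z)-7β,13,18-tris(tert-butyldimethylsilyloxy)-16-norlabda-8(17),12,14-triene
Product: 23 cis-fused bicyclo[4.2.0]oct-3-ene-2,5-dione (cyclobutane Q5–C12–C13–Q6) carrying 3-methoxy (Q2), 6-(5,7-diacetoxy-4-oxochromen-2-yl) (Q5), 7-[C11 methylene of the 7β,18-bis(silyloxy)decalin] (C12, on the convex face, cis to the chromone), 8-(tert-butyldimethylsilyloxy) and 8-vinyl (C13)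
Conditions: dichlorotitanium trans-2,2-dimethyl-α,α,α′,α′-tetraphenyl-1,3-dioxolane-4,5-dimethanolate, TiCl2(C31H28O4) (2.2 equiv, the antipode that gives 23), CH2Cl2, −78 °C, 2 h; cold quench with aq. NaHCO3
Reagents that add atoms: none
Why: Chelation of the tetravalent titanium Lewis acid by the Q1 carbonyl and the Q2 methoxy group should direct the nucleophilic enol-ether carbon C12 to Q5 (Mukaiyama–Michael step of the known formal [2+2] cycloaddition of 2-alkoxy-1,4-benzoquinones with electron-rich alkenes), after which the silyloxyallyl cation closes at C13 on the titanium enolate carbon Q6 (4-exo aldol closure) with the diene π-system endo, so that C11, trans to the vinyl group in the (Z)-enol ether, lies on the convex face cis to the chromone; the TADDOLate ligand selects the quinone face and the quaternary Q5 rules out aromatisation.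

**Step 18**
Reactants: 23 the silyloxy-vinyl cyclobutane of step 17
Product: 25 5′,7′-di-O-acetyl-7,18-bis-O-(tert-butyldimethylsilyl)-13-(tert-butyldimethylsilyloxy)-16-nordichrostachine A (cis-fused cyclohexene silyl enol ether, ring Q5–C12–C13(OTBS)=C14–C15–Q6), via ring-opened silyl dienol ether 24 (not isolated)
Conditions: TBSOTf (0.1 equiv), 2,6-di-tert-butylpyridine (0.2 equiv), CH2Cl2, −40 → 0 °C
Reagents that add atoms: none
Why: The silyl triflate binds the Q1 carbonyl and the strained β-silyloxy ketone undergoes retro-aldol cleavage of the Q6–C13 bond (donor: the silyloxy/vinyl carbon C13; acceptor: the Q1 ketone) with silyl transfer to O–Q1 to give 24, whose re-silylated vinyl ketone is then attacked at the vinyl terminus C15 by the Q6 terminus of the silyl dienol ether, regenerating the silyl triflate. The closest known reaction type is the Lewis-acid ring expansion of 1-silyloxy-1-vinylcyclobutanes to cyclohexene silyl enol ethers, the stepwise Mukaiyama–Michael/aldol manifold of 2-silyloxydienes with hindered enones. The cyclohexene ring (Q5, C12, C13, C14, C15, Q6) closes 6-endo-trig at C15, so the four-membered ring grows by the two vinyl carbons. The only new stereocentre, Q6, is set cis to the Q5–C12 bond because the three-atom tether C12–C13=C14 can reach only that face of the planar dienol ether, while Q5 and C12 are carried through unchanged. The step needs C-attack at C15 rather than return to C13, attack by the enol-ether carbon Q3 or O-alkylation: the aldol-type closures are strained and reversible, triflate is non-nucleophilic so no demethylation can trap a Q3 adduct, the pyridine base removes free acid that could move the exocyclic alkene, and the quaternary Q5 blocks aromatisation, so the unstrained conjugate adduct 25 is the sink.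

**Step 19**
Reactants: 25 the C13 silyl enol ether of step 18
Product: 26 5′,7′-di-O-acetyl-7,18-bis-O-(tert-butyldimethylsilyl)-13-(trifluoromethanesulfonyloxy)-16-nordichrostachine A (enol triflate C13(OTf)=C14)
Conditions: PhNTf2, CsF, DME, rt
Reagents that add atoms: N-phenylbis(trifluoromethanesulfonimide), O=S(=O)(N(c1ccccc1)S(=O)(=O)C(F)(F)F)C(F)(F)F
Why: Fluoride unmasks the regiodefined C13–C14 enolate from the silyl enol ether in the presence of the triflating agent, so the enol triflate should form with retention of the double-bond position and without strong base; the alkyl TBS ethers are inert to CsF in DME.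

**Step 20**
Reactants: 26 the enol triflate of step 19
Product: 27 5′,7′-di-O-acetyl-7,18-bis-O-(tert-butyldimethylsilyl)dichrostachine A
Conditions: MeZnCl, Pd(PPh3)4 (5 mol%), THF, rt → 45 °C
Reagents that add atoms: methylzinc chloride, C[Zn]Cl
Why: Negishi coupling of the alkenyl triflate with the methylzinc reagent (zerovalent palladium catalyst) should replace the helper oxygen by the C13 methyl group; organozinc halides do not add to ketones or uncatalysed to enones.

**Step 21**
Reactants: 27 5′,7′-di-O-acetyl-7,18-bis-O-(tert-butyldimethylsilyl)dichrostachine A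
Product: 28 7,18-bis-O-(tert-butyldimethylsilyl)dichrostachine A
Conditions: NH4OAc, MeOH/H2O 4:1, rt
Reagents that add atoms: none
Why: Aryl acetates are cleaved under these near-neutral conditions, which should spare the enedione, the base-sensitive cis ring fusion and the silyl ethers.

**Step 22**
Reactants: 28 7,18-bis-O-(tert-butyldimethylsilyl)dichrostachine A
Product: 29 dichrostachine A
Conditions: HF·pyridine, pyridine, THF, 0 °C → rt
Reagents that add atoms: none
Why: Buffered HF·pyridine should remove the primary and the allylic secondary silyl ether without ionising the allylic alcohol or touching the vinylogous ester.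

**Compound list**
1 | (2E,6E)-farnesyl bromide | CC(C)=CCC/C(C)=C/CC/C(C)=C/CBr | starting material
2 | methyl acetate | CC(=O)OC | starting material
3 | methyl (4E,8E)-5,9,13-trimethyltetradeca-4,8,12-trienoate | CC(C)=CCC/C(C)=C/CC/C(C)=C/CCC(=O)OC | intermediate
4 | methyl (4E,8E,12E)-14-hydroxy-5,9,13-trimethyltetradeca-4,8,12-trienoate | OC/C(C)=C/CC/C(C)=C/CC/C(C)=C/CCC(=O)OC | intermediate
5 | methyl (4E,8E)-11-[(2S,3S)-3-(hydroxymethyl)-3-methyloxiran-2-yl]-5,9-dimethylundeca-4,8-dienoate | C[C@@]1(CO)O[C@H]1CC/C(C)=C/CC/C(C)=C/CCC(=O)OC | intermediate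
6 | TBS ether of 5 | C[C@@]1(CO[Si](C)(C)C(C)(C)C)O[C@H]1CC/C(C)=C/CC/C(C)=C/CCC(=O)OC | intermediate
7 | methyl 18-(tert-butyldimethylsilyloxy)-3β-hydroxy-14,15,16-trinorlabd-8(17)-en-13-oate | C=C1CC[C@H]2[C@](C)(CO[Si](C)(C)C(C)(C)C)[C@@H](O)CC[C@]2(C)[C@H]1CCC(=O)OC | intermediate
8 | 3β-O-phenoxythiocarbonyl derivative of 7 | C=C1CC[C@H]2[C@](C)(CO[Si](C)(C)C(C)(C)C)[C@@H](OC(=S)Oc3ccccc3)CC[C@]2(C)[C@H]1CCC(=O)OC | intermediate
9 | methyl 18-(tert-butyldimethylsilyloxy)-14,15,16-trinorlabd-8(17)-en-13-oate | C=C1CC[C@H]2[C@](C)(CO[Si](C)(C)C(C)(C)C)CCC[C@]2(C)[C@H]1CCC(=O)OC | intermediate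
10 | 7α-hydroxy derivative of 9 | C=C1[C@H](O)C[C@H]2[C@](C)(CO[Si](C)(C)C(C)(C)C)CCC[C@]2(C)[C@H]1CCC(=O)OC | intermediate
11 | 7-oxo derivative of 9 | C=C1C(=O)C[C@H]2[C@](C)(CO[Si](C)(C)C(C)(C)C)CCC[C@]2(C)[C@H]1CCC(=O)OC | intermediate
12 | 7β-hydroxy derivative of 9 | C=C1[C@@H](O)C[C@H]2[C@](C)(CO[Si](C)(C)C(C)(C)C)CCC[C@]2(C)[C@H]1CCC(=O)OC | intermediate
13 | methyl 7β,18-bis(tert-butyldimethylsilyloxy)-14,15,16-trinorlabd-8(17)-en-13-oate | C=C1[C@@H](O[Si](C)(C)C(C)(C)C)C[C@H]2[C@](C)(CO[Si](C)(C)C(C)(C)C)CCC[C@]2(C)[C@H]1CCC(=O)OC | intermediate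
14 | N-methoxy-N-methyl amide of the acid of 13 (Weinreb amide) | C=C1[C@@H](O[Si](C)(C)C(C)(C)C)C[C@H]2[C@](C)(CO[Si](C)(C)C(C)(C)C)CCC[C@]2(C)[C@H]1CCC(=O)N(C)OC | intermediate
15 | 7β,18-bis(tert-butyldimethylsilyloxy)-16-norlabda-8(17),14-dien-13-one | C=C1[C@@H](O[Si](C)(C)C(C)(C)C)C[C@H]2[C@](C)(CO[Si](C)(C)C(C)(C)C)CCC[C@]2(C)[C@H]1CCC(=O)C=C | intermediate
16 | (12Z)-7β,13,18-tris(tert-butyldimethylsilyloxy)-16-norlabda-8(17),12,14-triene | C=C1[C@@H](O[Si](C)(C)C(C)(C)C)C[C@H]2[C@](C)(CO[Si](C)(C)C(C)(C)C)CCC[C@]2(C)[C@H]1C/C=C(\O[Si](C)(C)C(C)(C)C)C=C | intermediate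
17 | 2,4,6-trihydroxyacetophenone | CC(=O)c1c(O)cc(O)cc1O | starting material
18 | 2,4,5-trimethoxybenzoyl chloride | COc1cc(OC)c(OC)cc1C(Cl)=O | starting material
19 | 1-(2,4,6-trihydroxyphenyl)-3-(2,4,5-trimethoxyphenyl)propane-1,3-dione | COc1cc(OC)c(OC)cc1C(=O)CC(=O)c1c(O)cc(O)cc1O | intermediate
20 | 5,7-dihydroxy-2-(2,4,5-trimethoxyphenyl)-4H-chromen-4-one | COc1cc(OC)c(OC)cc1-c1cc(=O)c2c(O)cc(O)cc2o1 | intermediate
21 | 5,7-diacetoxy-2-(2,4,5-trimethoxyphenyl)-4H-chromen-4-one | COc1cc(OC)c(OC)cc1-c1cc(=O)c2c(OC(C)=O)cc(OC(C)=O)cc2o1 | intermediate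
22 | 2-(5,7-diacetoxy-4-oxo-4H-chromen-2-yl)-5-methoxy-1,4-benzoquinone | COC1=CC(=O)C(=CC1=O)c1cc(=O)c2c(OC(C)=O)cc(OC(C)=O)cc2o1 | intermediate
23 | silyloxy-vinyl cyclobutane (formal [2+2] adduct; vinyl on the concave face, OTBS and C11 on the convex face) | C=C1[C@@H](O[Si](C)(C)C(C)(C)C)C[C@H]2[C@](C)(CO[Si](C)(C)C(C)(C)C)CCC[C@]2(C)[C@H]1C[C@H]3[C@]4(c5cc(=O)c6c(OC(C)=O)cc(OC(C)=O)cc6o5)C(=O)C=C(OC)C(=O)[C@@H]4[C@]3(O[Si](C)(C)C(C)(C)C)C=C | intermediate
24 | ring-opened Q1-silyl dienol ether with free C13 vinyl ketone | C=C1[C@@H](O[Si](C)(C)C(C)(C)C)C[C@H]2[C@](C)(CO[Si](C)(C)C(C)(C)C)CCC[C@]2(C)[C@H]1C[C@H](C(=O)C=C)[C@@]3(c4cc(=O)c5c(OC(C)=O)cc(OC(C)=O)cc5o4)C=C(O[Si](C)(C)C(C)(C)C)C(OC)=CC3=O | intermediate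
25 | ring-expanded C13 silyl enol ether | C=C1[C@@H](O[Si](C)(C)C(C)(C)C)C[C@H]2[C@](C)(CO[Si](C)(C)C(C)(C)C)CCC[C@]2(C)[C@H]1C[C@@H]1C(O[Si](C)(C)C(C)(C)C)=CC[C@H]2C(=O)C(OC)=CC(=O)[C@@]12c1cc(=O)c2c(OC(C)=O)cc(OC(C)=O)cc2o1 | intermediate
26 | C13 enol triflate | C=C1[C@@H](O[Si](C)(C)C(C)(C)C)C[C@H]2[C@](C)(CO[Si](C)(C)C(C)(C)C)CCC[C@]2(C)[C@H]1C[C@@H]1C(OS(=O)(=O)C(F)(F)F)=CC[C@H]2C(=O)C(OC)=CC(=O)[C@@]12c1cc(=O)c2c(OC(C)=O)cc(OC(C)=O)cc2o1 | intermediate
27 | 5′,7′-di-O-acetyl-7,18-bis-O-(tert-butyldimethylsilyl)dichrostachine A | C=C1[C@@H](O[Si](C)(C)C(C)(C)C)C[C@H]2[C@](C)(CO[Si](C)(C)C(C)(C)C)CCC[C@]2(C)[C@H]1C[C@@H]1C(C)=CC[C@H]2C(=O)C(OC)=CC(=O)[C@@]12c1cc(=O)c2c(OC(C)=O)cc(OC(C)=O)cc2o1 | intermediate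
28 | 7,18-bis-O-(tert-butyldimethylsilyl)dichrostachine A | C=C1[C@@H](O[Si](C)(C)C(C)(C)C)C[C@H]2[C@](C)(CO[Si](C)(C)C(C)(C)C)CCC[C@]2(C)[C@H]1C[C@@H]1C(C)=CC[C@H]2C(=O)C(OC)=CC(=O)[C@@]12c1cc(=O)c2c(O)cc(O)cc2o1 | intermediate
29 | dichrostachine A | C=C1[C@@H](O)C[C@H]2[C@](C)(CO)CCC[C@]2(C)[C@H]1C[C@@H]1C(C)=CC[C@H]2C(=O)C(OC)=CC(=O)[C@@]12c1cc(=O)c2c(O)cc(O)cc2o1 | target

**Totals**
Total step count: 22. Longest linear sequence: 19 steps (steps 1–13, then 17–22).

**Steps most likely to fail**

Step 17. What may go wrong: poor facial or endo/exo selection in the first C–C bond formation at the hindered Q5, or collapse of the ion pair on the Q4 oxygen or on Q3 instead of on Q6. The fallback splits the union into two events. It sets out from 22 and 16 and uses a copper-catalysed Mukaiyama–Michael addition (Cu(OTf)2 with the enantiomer of 2,2′-isopropylidenebis(4-tert-butyl-2-oxazoline) that leads to 24, CH2Cl2, −78 °C; two-point binding through the Q1 carbonyl and the Q2 methoxy group). The silyl group moves to the Q1 oxygen, so the open-chain silyl dienol ether 24 is isolated. Compound 24 is then closed 6-endo under the conditions of step 18, and the route is rejoined at 25. No compound outside the list is made (F0).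

Step 18. What may go wrong: return to the cyclobutane without turnover, closure at Q3 to a bridged bicycle, loss of the silyl group with polymerisation of the vinyl ketone, or acid-induced migration of the exocyclic alkene. The fallback is the anionic form of the same ring expansion. It sets out from 15, which with TESOTf/Et3N should give the triethylsilyl dienol ether F1. Union with 22 as in step 17 should give the triethylsilyloxy cyclobutane F2. HF·pyridine buffered with pyridine at −20 °C should remove only the triethylsilyl ether to give the cyclobutanol F3. KN(SiMe3)2 (1.05 equiv) in THF at −78 °C, followed by PhNTf2, then forms the potassium alkoxide, which undergoes retro-aldol opening and intramolecular Michael closure (oxyanion-driven two-carbon ring expansion of a 1-vinylcyclobutanol). The resulting C13–C14 enolate is triflated in the same flask, and the route is rejoined at 26.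

Step 19. What may go wrong: fluoride-induced loss of the aryl acetates, or equilibration of the liberated enolate (scrambling of the double-bond position, epimerisation at Q6, retro-Michael opening). The fallback goes through the ketone and uses electrophilic O-triflation instead of an enolate. It sets out from 25, which AcOH/THF/H2O should hydrolyse at the silyl enol ether only, giving the C13 ketone F4. Tf2O with 2,6-di-tert-butyl-4-methylpyridine in CH2Cl2 at −20 °C should then give the less substituted enol triflate, because the hindered base can reach only the C14 protons (C12–H is shielded by the quaternary Q5). The route is rejoined at 26.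

**Further compounds**
F0 | step 17 | none | none
F1 | step 18 | (12Z)-7β,18-bis(tert-butyldimethylsilyloxy)-13-(triethylsilyloxy)-16-norlabda-8(17),12,14-triene | C=C1[C@@H](O[Si](C)(C)C(C)(C)C)C[C@H]2[C@](C)(CO[Si](C)(C)C(C)(C)C)CCC[C@]2(C)[C@H]1C/C=C(\O[Si](CC)(CC)CC)C=C
F2 | step 18 | triethylsilyloxy analogue of cyclobutane 23 | C=C1[C@@H](O[Si](C)(C)C(C)(C)C)C[C@H]2[C@](C)(CO[Si](C)(C)C(C)(C)C)CCC[C@]2(C)[C@H]1C[C@H]3[C@]4(c5cc(=O)c6c(OC(C)=O)cc(OC(C)=O)cc6o5)C(=O)C=C(OC)C(=O)[C@@H]4[C@]3(O[Si](CC)(CC)CC)C=C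
F3 | step 18 | free cyclobutanol corresponding to 23 | C=C1[C@@H](O[Si](C)(C)C(C)(C)C)C[C@H]2[C@](C)(CO[Si](C)(C)C(C)(C)C)CCC[C@]2(C)[C@H]1C[C@H]3[C@]4(c5cc(=O)c6c(OC(C)=O)cc(OC(C)=O)cc6o5)C(=O)C=C(OC)C(=O)[C@@H]4[C@]3(O)C=C
F4 | step 19 | C13 ketone from hydrolysis of 25 | C=C1[C@@H](O[Si](C)(C)C(C)(C)C)C[C@H]2[C@](C)(CO[Si](C)(C)C(C)(C)C)CCC[C@]2(C)[C@H]1C[C@@H]1C(=O)CC[C@H]2C(=O)C(OC)=CC(=O)[C@@]12c1cc(=O)c2c(OC(C)=O)cc(OC(C)=O)cc2o1
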